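**Retrosynthetic overview**
1. Target 18 is a linear hexamer: two butyrylfilicinic end rings, four butyrylphloroglucinol inner rings, five CH2 bridges. Cut the two outermost CH2–aryl bonds: two-fold Michael addition of tetramer 15 to methylene triketone 16, released in the flask from Mannich salt 6.
2. 15 ⇒ bis-Mannich salt 11 + 2 × butyrylphloroglucinol 3 (Michael additions to o-quinone methides); 11 ⇒ dimer 9 + Eschenmoser's salt.
3. 9 ⇒ 2 × 3 + CH2O (hydroxymethylation, dehydration, Michael); 6 ⇒ butyrylfilicinic acid 5 + Eschenmoser's salt (Mannich).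
4. 5 ⇒ 3 by dearomative gem-dimethylation; 3 ⇒ phloroglucinol 1 + butanoyl chloride 2 (Friedel–Crafts).
5. Ring order: no ring is built; all six carbocycles come from 1. The four aromatic rings are linked first (9, then 15); the two filicinic rings are attached last, so the most labile bridges see no later step.

Assumption: the target has no stereocentre (every sp3 carbon carries two identical groups), so it is achiral and no stereocontrol is needed; it is drawn in the tautomer of the given SMILES.

**Step 1**
Reactants: 1 phloroglucinol (anhydrous); 2 butanoyl chloride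
Product: 3 butyrylphloroglucinol
Conditions: AlCl3 (3.5 equiv), PhNO2–CH2Cl2, 0 °C → 45 °C, 3 h; then ice/1 M HCl
Reagents that add atoms: none
Why: Friedel–Crafts C-acylation of the very electron-rich ring stops at the mono-ketone because the first acyl group (chelated to aluminium) deactivates the ring; no stereocentre.

**Step 2**
Reactants: 3 butyrylphloroglucinol
Product: 5 butyrylfilicinic acid, via 3-methyl ketone 4 (not isolated)
Conditions: NaOMe (3.2 equiv), MeI (2.2 equiv), MeOH, 0 °C → rt, 16 h; then 1 M HCl; chromatography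
Reagents that add atoms: iodomethane, CI
Why: Dearomative double C-alkylation of the phloroglucinol polyanion; the second methylation at the same carbon is driven by formation of the stabilised β-triketone (vinylogous acid) anion, and no stereocentre is formed.

**Step 3**
Reactants: 5 butyrylfilicinic acid
Product: 6 filicinic Mannich salt (hydroiodide)
Conditions: Eschenmoser's salt (1.05 equiv), MeCN, 0 °C, 2 h (5 added to the salt); Et2O precipitation, filtered, recrystallised MeOH–Et2O
Reagents that add atoms: N,N-dimethylmethyleneiminium iodide (Eschenmoser's salt), C=[N+](C)C.[I-]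
Why: Mannich reaction of the only free enol carbon with a preformed iminium ion; without base the product stays N-protonated and un-ionised, so it cannot eliminate and alkylate unreacted 5.

**Step 4**
Reactants: 3 butyrylphloroglucinol (6 equiv)
Product: 9 methylenebis(butyrylphloroglucinol), via hydroxymethyl ketone 7 (not isolated), via quinone methide 8 (not isolated)
Conditions: 37 % aq. CH2O (1 equiv), KOH (cat.), H2O–MeOH, 0 °C → rt, 30 min; then 1 M HCl; chromatography, excess 3 recovered
Reagents that add atoms: formaldehyde, C=O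
Why: Lederer–Manasse hydroxymethylation (aldol-type addition of the phenolate carbon to formaldehyde), base-induced dehydration to the o-quinone methide and Michael addition of a second phenolate; the six-fold excess of 3 suppresses higher oligomers.

**Step 5**
Reactants: 9 methylenebis(butyrylphloroglucinol)
Product: 11 bis-Mannich salt (bis-hydroiodide), via mono-Mannich salt 10 (not isolated)
Conditions: Eschenmoser's salt (2.3 equiv), MeCN, 0 °C → rt, 12 h; Et2O, filtered
Reagents that add atoms: N,N-dimethylmethyleneiminium iodide (Eschenmoser's salt), C=[N+](C)C.[I-]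
Why: Aromatic Mannich aminomethylation at the single unsubstituted, doubly hydroxy-activated carbon of each ring, so exhaustive reaction is unambiguous; the acidic medium keeps the benzylic amines protonated and inert.

**Step 6**
Reactants: 11 bis-Mannich salt; 3 butyrylphloroglucinol (12 equiv)
Product: 15 linear tetramer, via quinone methide 12 (not isolated), via trimer Mannich salt 13 (not isolated), via quinone methide 14 (not isolated)
Conditions: NaOAc (2.5 equiv), MeCN–DMF 4:1, 45 °C, N2, 4 h; AcOH quench; chromatography, excess 3 recovered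
Reagents that add atoms: none
Why: Acetate frees the ammonium phenolate zwitterion, which loses Me2NH (E1cB) to an o-quinone methide that the ring carbon of 3 attacks in a Michael addition followed by re-aromatisation; the large excess of 3 keeps each molecule of 3 to one alkylation.

**Step 7**
Reactants: 15 linear tetramer; 6 filicinic Mannich salt (2.3 equiv)
Product: 18 target hexamer, via methylene triketone 16 (not isolated), via mono-capped pentamer 17 (not isolated)
Conditions: NaOAc (2.5 equiv), MeCN–DMF 4:1, 0 °C → rt, N2, 6 h (6 added in portions); AcOH quench; Sephadex LH-20 (MeOH–CHCl3, 0.1 % AcOH), crystallisation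
Reagents that add atoms: none
Why: Acetate ionises the acidic enol of 6, the betaine loses Me2NH at or below rt to the exo-methylene triketone, and the one free ring carbon at each end of 15 adds in a Michael reaction; the acetate buffer and low temperature avoid base-induced scrambling of the methylene bridges, and no stereocentre arises.

**Compound list**
1 | phloroglucinol (benzene-1,3,5-triol) | Oc1cc(O)cc(O)c1 | starting material
2 | butanoyl chloride | CCCC(=O)Cl | starting material
3 | butyrylphloroglucinol, 1-(2,4,6-trihydroxyphenyl)butan-1-one | CCCC(=O)c1c(O)cc(O)cc1O | intermediate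
4 | 1-(2,4,6-trihydroxy-3-methylphenyl)butan-1-one | CCCC(=O)c1c(O)cc(O)c(C)c1O | intermediate
5 | butyrylfilicinic acid, 2-butanoyl-3,5-dihydroxy-4,4-dimethylcyclohexa-2,5-dien-1-one | CCCC(=O)C1=C(O)C(C)(C)C(O)=CC1=O | intermediate
6 | 2-butanoyl-6-[(dimethylamino)methyl]-3,5-dihydroxy-4,4-dimethylcyclohexa-2,5-dien-1-one hydroiodide | CCCC(=O)C1=C(O)C(C)(C)C(O)=C(C[NH+](C)C)C1=O.[I-] | intermediate
7 | 1-[2,4,6-trihydroxy-3-(hydroxymethyl)phenyl]butan-1-one | CCCC(=O)c1c(O)cc(O)c(CO)c1O | intermediate
8 | 2-butanoyl-3,5-dihydroxy-6-methylidenecyclohexa-2,4-dien-1-one (o-quinone methide of 3) | CCCC(=O)C1=C(O)C=C(O)C(=C)C1=O | intermediate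
9 | bis(3-butanoyl-2,4,6-trihydroxyphenyl)methane | CCCC(=O)c1c(O)cc(O)c(Cc2c(O)cc(O)c(C(=O)CCC)c2O)c1O | intermediate
10 | 9 carrying one CH2NMe2 group on the free carbon of one ring, hydroiodide | CCCC(=O)c1c(O)cc(O)c(Cc2c(O)c(C[NH+](C)C)c(O)c(C(=O)CCC)c2O)c1O.[I-] | intermediate
11 | bis{3-butanoyl-5-[(dimethylamino)methyl]-2,4,6-trihydroxyphenyl}methane bis(hydroiodide) | CCCC(=O)c1c(O)c(C[NH+](C)C)c(O)c(Cc2c(O)c(C[NH+](C)C)c(O)c(C(=O)CCC)c2O)c1O.[I-].[I-] | intermediate
12 | 4-butanoyl-3,5-dihydroxy-6-methylidene-2-(arylmethyl)cyclohexa-2,4-dien-1-one, aryl = 3-butanoyl-5-[(dimethylammonio)methyl]-2,4,6-trihydroxyphenyl, iodide | CCCC(=O)C1=C(O)C(=C)C(=O)C(Cc2c(O)c(C[NH+](C)C)c(O)c(C(=O)CCC)c2O)=C1O.[I-] | intermediate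
13 | linear trimer: 3-butanoyl-2,4,6-trihydroxyphenyl–CH2–(5-butanoyl-2,4,6-trihydroxy-1,3-phenylene)–CH2–{3-butanoyl-5-[(dimethylammonio)methyl]-2,4,6-trihydroxyphenyl}, iodide | CCCC(=O)c1c(O)cc(O)c(Cc2c(O)c(Cc3c(O)c(C[NH+](C)C)c(O)c(C(=O)CCC)c3O)c(O)c(C(=O)CCC)c2O)c1O.[I-] | intermediate
14 | o-quinone methide of 13: end ring = 4-butanoyl-3,5-dihydroxy-6-methylidene-1-oxocyclohexa-2,4-dien-2-yl, joined through CH2 to the dimer part | CCCC(=O)c1c(O)cc(O)c(Cc2c(O)c(CC3=C(O)C(C(=O)CCC)=C(O)C(=C)C3=O)c(O)c(C(=O)CCC)c2O)c1O | intermediate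
15 | linear tetramer Ar–CH2–Ar'–CH2–Ar'–CH2–Ar (Ar = 3-butanoyl-2,4,6-trihydroxyphenyl, Ar' = 5-butanoyl-2,4,6-trihydroxy-1,3-phenylene) | CCCC(=O)c1c(O)cc(O)c(Cc2c(O)c(Cc3c(O)c(Cc4c(O)cc(O)c(C(=O)CCC)c4O)c(O)c(C(=O)CCC)c3O)c(O)c(C(=O)CCC)c2O)c1O | intermediate
16 | 2-butanoyl-3-hydroxy-4,4-dimethyl-6-methylidenecyclohex-2-ene-1,5-dione | CCCC(=O)C1=C(O)C(C)(C)C(=O)C(=C)C1=O | intermediate
17 | pentamer: 15 with one end carbon bearing the (3-butanoyl-2,4-dihydroxy-5,5-dimethyl-6-oxocyclohexa-1,3-dienyl)methyl group, other end free | CCCC(=O)C1=C(O)C(C)(C)C(O)=C(Cc2c(O)c(Cc3c(O)c(Cc4c(O)c(Cc5c(O)cc(O)c(C(=O)CCC)c5O)c(O)c(C(=O)CCC)c4O)c(O)c(C(=O)CCC)c3O)c(O)c(C(=O)CCC)c2O)C1=O | intermediate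
18 | CNP0237140.0: 15 with both end carbons joined through CH2 to the free ring carbon of butyrylfilicinic acid (achiral) | CCCC(=O)C1=C(O)C(C)(C)C(O)=C(Cc2c(O)c(Cc3c(O)c(Cc4c(O)c(Cc5c(O)c(CC6=C(O)C(C)(C)C(O)=C(C(=O)CCC)C6=O)c(O)c(C(=O)CCC)c5O)c(O)c(C(=O)CCC)c4O)c(O)c(C(=O)CCC)c3O)c(O)c(C(=O)CCC)c2O)C1=O | target

**Totals**
Total steps: 7. Longest linear sequence: 5 steps (1 → 3 → 9 → 11 → 15 → 18; steps 1, 4, 5, 6, 7). The branch 3 → 5 → 6 (steps 2, 3) joins at step 7.

**Three steps most likely to fail**

Step 2 (mixture of mono-, gem-di-, 3,5-di- and tri-methylated products). The fallback sets out from 3 and comes back at 5, replacing stoichiometric control by a blocking group. A second Friedel–Crafts acylation of 3 with 2 (AlCl3, PhNO2, 60 °C) gives 2,4-dibutyrylphloroglucinol F1, which has only one free ring carbon. MeI/NaOMe (MeOH, rt) can then methylate only there and gives 2,4-dibutyryl-6,6-dimethylcyclohexane-1,3,5-trione (enol form) F2. Acid retro-Claisen cleavage of one of its two equivalent acyl groups (6 M HCl–dioxane, 90 °C, stopped at mono-deacylation by HPLC) gives 5.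

Step 6 (two-fold statistical coupling; chain growth beyond the tetramer, hard separation). The fallback sets out from 6 and 3, uses 11, and comes back at 18, changing the order of bond formation. Salt 6 is treated with 5 equiv of 3 (NaOAc, MeCN, 0 °C → rt); Michael addition to 16 gives norflavaspidic acid BB F3, which has exactly one nucleophilic ring carbon. Then 11 and 2.2 equiv of F3 (NaOAc, MeCN–DMF, 40 °C) give 18 directly by two Michael additions. No tetramer with two open ends has to be isolated and step 7 is bypassed; the price is that the filicinic bridges are present during the last warming.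

Step 7 (self-condensation of 16, incomplete second capping, bridge scrambling). The fallback sets out from 15 and comes back at 18, reversing the polarity of the partners. Tetramer 15 is aminomethylated at both free end carbons (Eschenmoser's salt 2.3 equiv, MeCN, rt) to the tetramer bis-Mannich salt F4. F4 with 3 equiv of 5 (NaOAc, MeCN–DMF, 40 °C) gives 18: the o-quinone methides now sit on the aromatic end rings, and the strongly C-nucleophilic enol 5, with a single reactive carbon, is the Michael donor. Neither 6 nor 16 is handled.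

**Further compounds**
F1 | step 2 | 2,4-dibutyrylphloroglucinol, 1,1'-(2,4,6-trihydroxy-1,3-phenylene)di(butan-1-one) | CCCC(=O)c1c(O)cc(O)c(C(=O)CCC)c1O
F2 | step 2 | 2,4-dibutanoyl-3,5-dihydroxy-6,6-dimethylcyclohexa-2,4-dien-1-one | CCCC(=O)C1=C(O)C(C(=O)CCC)=C(O)C(C)(C)C1=O
F3 | step 6 | norflavaspidic acid BB: butyrylfilicinic acid joined at its free ring carbon through CH2 to C-3 of butyrylphloroglucinol | CCCC(=O)C1=C(O)C(C)(C)C(O)=C(Cc2c(O)cc(O)c(C(=O)CCC)c2O)C1=O
F4 | step 7 | 15 carrying a CH2NMe2 group on each free end carbon, bis(hydroiodide) | CCCC(=O)c1c(O)c(C[NH+](C)C)c(O)c(Cc2c(O)c(Cc3c(O)c(Cc4c(O)c(C[NH+](C)C)c(O)c(C(=O)CCC)c4O)c(O)c(C(=O)CCC)c3O)c(O)c(C(=O)CCC)c2O)c1O.[I-].[I-]
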